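(The earlier runs and the new flask stem from a simulated flask with made-up constants, noise included.)

If you know how long X takes to fall back in a flask, and how far a change of temperature shifts that time in powers of ten, you can place each flask on a ladder of times before it is run.

in all of them: G 0.48 mol%

|  | E | Q | temperature | remark | time |
|---|---|---|---|---|---|
| violet | 15 mM | 1.2 equiv | 42 °C | run made earlier |  |
| grey | 34 mM | 1.2 equiv | 70 °C | run made earlier |  |
| east | 23 mM | 1.20 equiv | 80 °C |  | 8.0 d |
| south-west | 23 mM | 1.20 equiv | 30 °C |  | 8.0 d |
| south | 23 mM | 1.20 equiv |  | at 80 °C until 4.0 d, from then on at 30 °C | 8.0 d |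
| south-east | 23 mM | 1.20 equiv | 55 °C |  | 8.0 d |

| violet: time / d | violet: X / % | grey: time / d | grey: X / % |
|---|---|---|---|
| 10.0 | 20.3 | 0.833 | 13.8 |
| 20.0 | 10.7 | 2.08 | 9.4 |
| 30.0 | 8.3 | 5.00 | 9.5 |
| 40.0 | 6.1 | 10.0 | 8.5 |

(readings scatter by 0.5 percentage points)



1. the best flask by amount of X, in percent of the E charged; "all alike" if 1.5 percentage points covers them all (east / south-west / south / south-east / all alike)
2. amount of X at the end, in percent of the E charged, east
3. amount of X at the end, in percent of the E charged, south-west
4. amount of X at the end, in percent of the E charged, south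
5. amount of X at the end, in percent of the E charged, south-east

Here c(X), in percent of the E charged, climbs early and then sinks towards a floor. I take the last reading of each run as its floor and use the relaxation time, in which the excess of c(X) above the floor shrinks by a factor of e. The violet run at 42 °C gives 8.87 d. The grey run at 70 °C gives 0.703 d, a rough reading, as its second excess is 0.9 percentage points against a scatter of 0.5 points. I set aside that the two runs differ in charge. I assume that the logarithm of this time falls along a straight line with temperature, and the degrees that buy one power of ten are the ten-step, 25.4 K.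

Now the ladder, against the run of 8.0 d. East, at 80 °C, has 0.284 d, far shorter than the run, so by my reckoning it sits on its floor, near the last grey reading of 8.5%. South-east, at 55 °C, has 2.73 d, shorter than the run, which lasts 2.93 of these, so it lands close to its floor. South spends its last 4.00 d at 30 °C, where the time is 26.3 d, so those days are 0.152 of it, and south should stay near what its hot stretch left, close to east. South-west has that same time throughout, longer than at the two hotter temperatures and longer than the run, so I call it best, at the first violet reading of 20.3% or more. The forecast names south-west, with south-west at 30% (“still near the peak”), east 10%, south 9.6% and south-east 8.5%.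

    X + G ⇌ D + G, rate k1*[G]*[X] forward; the back reaction follows from the equilibrium constant (k = 840 M⁻¹ h⁻¹, Ea = 73.0 kJ mol⁻¹)
    E + Q ⇌ D (K = 420 M⁻¹, k = 15.0 M⁻¹ h⁻¹, Ea = 72.0 kJ mol⁻¹, ΔH = −57.0 kJ mol⁻¹)
    G → J (k = 0.00250 h⁻¹, Ea = 123 kJ mol⁻¹)
    E + Q ⇌ X (K = 57.0 M⁻¹, k = 30.0 M⁻¹ h⁻¹, Ea = 88.0 kJ mol⁻¹, ΔH = −36.0 kJ mol⁻¹)
    (constants at 80 °C)

South-west ends higher than the others, at 26.8%, against east 9.68%, south 11.1% and south-east 7.72%. At 8.00 d, 0.304 of its relaxation time, south-west still makes X 1.13 times faster than it uses it up, each step taken net; at 80.0 d, 3.04 relaxation times, it holds 5.71%. With the ten-step of 25.4 K, a neighbour like south-west kept at 45 °C has a relaxation time of 6.76 d, shorter than the run, and it ends at 15.6%.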